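**Retrosynthetic overview**

1. After a final alcohol-to-ketone oxidation, the cyclohexane ring is opened at the bond between its carbonyl carbon and the neighbouring gem-dimethyl carbon; forward, a tertiary alkyl radical made by titanium-mediated homolysis of a tertiary C–OH bond closes 6-exo onto an aldehyde.
2. Enabling feature: the quaternary CMe2 ring carbon sits directly beside the ring C=O and is 1,6 to it through the methylidene-bearing carbon; this CMe2 carbon, the adjacent CH stereocentre and the (E)-3-methylpentenyl chain up to the ether oxygen are exactly C7, C6 and C5–C1 of geraniol.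
3. The acyclic hydroxy aldehyde comes from (R)-6,7-epoxygeraniol (Shi epoxidation of geranyl acetate sets the only stereocentre) by SN2 opening at C6 with a 2-metallated 1-alkene carrying a masked aldehyde; inversion gives the (R) centre and leaves the tertiary alcohol that becomes the radical.
4. The aryl ether is made by Mitsunobu coupling of the primary allylic alcohol with 4-hydroxy-5-methylcoumarin before cyclisation, so the coumarin also caps that oxygen.
5. Ring order: the pyranone ring of the coumarin first (step 5), the cyclohexane ring second (step 8).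

Key step: step 8

Assumption: the carbinol carbon created in step 8 is carried as a mixture of epimers (no descriptor in 13 and 14), because step 9 converts it into the carbonyl group.

**Route**

Step 1
Reactants: 1 geranyl acetate
Product: 2 (2E)-5-[(2R)-3,3-dimethyloxiran-2-yl]-3-methylpent-2-en-1-yl acetate
Conditions: D-fructose-derived Shi ketone (30 mol %), Oxone, K2CO3, Bu4NHSO4 (cat.), MeCN/CH2(OMe)2/aq. Na2B4O7 buffer, 0 °C
Reagents that add atoms: Oxone (potassium peroxymonosulfate, KHSO5), [K+].[O-]S(=O)(=O)OO
Why: Shi asymmetric epoxidation, in which the chiral dioxirane should oxidise the electron-rich distal trisubstituted alkene (the proximal one is deactivated by the allylic acetate) through the spiro transition state that sets the (R) configuration of the oxirane CH carbon.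

Step 2
Reactants: 2 (2E)-5-[(2R)-3,3-dimethyloxiran-2-yl]-3-methylpent-2-en-1-yl acetate
Product: 3 (2E)-5-[(2R)-3,3-dimethyloxiran-2-yl]-3-methylpent-2-en-1-ol
Conditions: K2CO3 (0.2 equiv), MeOH, 0 °C to rt
Reagents that add atoms: none
Why: Base-catalysed transesterification (methanolysis) removes the acetate without touching the epoxide or its stereocentre.

Step 3
Reactants: 4 2,3-dibromoprop-1-ene, 5 (1,3-dioxolan-2-ylmethyl)magnesium bromide
Product: 6 2-(3-bromobut-3-en-1-yl)-1,3-dioxolane
Conditions: CuI (5 mol %), THF, 0 °C to rt
Reagents that add atoms: none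
Why: Copper-catalysed allylic substitution of the allylic bromide by the Grignard reagent leaves the vinylic bromide intact, and SN2 and SN2' attack give the same 2-bromoalkene.

Step 4
Reactants: 6 2-(3-bromobut-3-en-1-yl)-1,3-dioxolane, 3 (2E)-5-[(2R)-3,3-dimethyloxiran-2-yl]-3-methylpent-2-en-1-ol
Product: 8 (2E,6R)-6-[4-(1,3-dioxolan-2-yl)but-1-en-2-yl]-3,7-dimethyloct-2-ene-1,7-diol, via alkenylmagnesium bromide 7 (not isolated)
Conditions: Mg, THF, 45 °C; then 3 (0.33 equiv), CuI (20 mol %), THF, −30 °C to rt; aqueous work-up
Reagents that add atoms: none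
Why: Copper-catalysed Grignard opening of a trisubstituted epoxide, in which the alkenylcopper species should attack the less substituted oxirane carbon in an SN2 manner with inversion, turning the (R)-epoxide carbon into the (6R) centre, while one extra equivalent of 7 is consumed by the free hydroxyl.

Step 5
Reactants: 9 1-(2-hydroxy-6-methylphenyl)ethan-1-one
Product: 10 4-hydroxy-5-methyl-2H-chromen-2-one
Conditions: NaH, diethyl carbonate, PhMe, 110 °C; then aq. HCl
Reagents that add atoms: diethyl carbonate, CCOC(=O)OCC
Why: Claisen-type C-acylation of the methyl ketone enolate by diethyl carbonate followed by lactonisation onto the phenoxide is the standard construction of 4-hydroxycoumarins.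

Step 6
Reactants: 8 (2E,6R)-6-[4-(1,3-dioxolan-2-yl)but-1-en-2-yl]-3,7-dimethyloct-2-ene-1,7-diol, 10 4-hydroxy-5-methyl-2H-chromen-2-one
Product: 11 4-{[(2E,6R)-6-[4-(1,3-dioxolan-2-yl)but-1-en-2-yl]-7-hydroxy-3,7-dimethyloct-2-en-1-yl]oxy}-5-methyl-2H-chromen-2-one
Conditions: PPh3, DIAD, THF, 0 °C to rt
Reagents that add atoms: none
Why: Mitsunobu etherification, in which the acidic 4-hydroxycoumarin is alkylated on O4 by SN2 displacement at the activated primary allylic alcohol while the tertiary hydroxyl is too hindered to be activated.

Step 7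
Reactants: 11 4-{[(2E,6R)-6-[4-(1,3-dioxolan-2-yl)but-1-en-2-yl]-7-hydroxy-3,7-dimethyloct-2-en-1-yl]oxy}-5-methyl-2H-chromen-2-one
Product: 12 (5R,8E)-5-(2-hydroxypropan-2-yl)-8-methyl-10-[(5-methyl-2-oxo-2H-chromen-4-yl)oxy]-4-methylidenedec-8-enal
Conditions: 2 M aq. HCl, THF, rt
Reagents that add atoms: water, O
Why: Acid-catalysed acetal hydrolysis should free the aldehyde under conditions mild enough for the tertiary alcohol, the allylic coumarinyl ether and the 1,1-disubstituted alkene.

Step 8
Reactants: 12 (5R,8E)-5-(2-hydroxypropan-2-yl)-8-methyl-10-[(5-methyl-2-oxo-2H-chromen-4-yl)oxy]-4-methylidenedec-8-enal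
Product: 14 4-{[(2E)-5-[(1R)-3-hydroxy-2,2-dimethyl-6-methylidenecyclohexyl]-3-methylpent-2-en-1-yl]oxy}-5-methyl-2H-chromen-2-one, via triethylsilyl ether 13 (not isolated)
Conditions: Cp*TiCl3 (20 mol %), Zn dust, Et3SiCl, THF, 60 °C, slow addition of 12; then 1 M aq. HCl, THF, rt
Reagents that add atoms: none
Why: Proposed new method: the tertiary hydroxyl of 12 should exchange onto the titanium catalyst, and once Zn has reduced the metal to trivalent titanium the C–O bond should homolyse to a tertiary alkyl radical at the gem-dimethyl carbon, which adds to the titanium-bound aldehyde carbon while the oxygen is captured as a tetravalent titanium alkoxide that Et3SiCl silylates to 13, releasing the catalyst. The closest known reaction types are the Cp*TiCl3/Zn/Et3SiCl dehydroxylative radical alkylation of tertiary alcohols with electron-poor alkenes and the Cp2TiCl-mediated cyclisation of epoxide-derived tertiary radicals onto aldehydes and ketones, and this step is their intramolecular merger. The cyclohexane ring is closed in the 6-exo-trig mode onto C=O, helped by the gem-dimethyl group and the sp2 methylidene carbon in the tether. The new carbinol stereocentre is not controlled and is erased in step 9, while the existing (R) centre lies beta to the radical and is not touched. The step needs chemoselectivity for the aldehyde over the two alkenes, which is secured because radical addition to a C=O carbon six atoms away is far faster than 5-exo or 6-endo attack on the hindered trisubstituted side-chain alkene, attack on the adjacent methylidene would give a three- or four-membered ring, and capture of the oxygen by titanium makes the carbonyl addition irreversible. Only the tertiary hydroxyl can give a stabilised radical, and aliphatic aldehydes are not reduced by trivalent titanium.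

Step 9
Reactants: 14 4-{[(2E)-5-[(1R)-3-hydroxy-2,2-dimethyl-6-methylidenecyclohexyl]-3-methylpent-2-en-1-yl]oxy}-5-methyl-2H-chromen-2-one
Product: 15 4-{[(2E)-5-[(1R)-2,2-dimethyl-6-methylidene-3-oxocyclohexyl]-3-methylpent-2-en-1-yl]oxy}-5-methyl-2H-chromen-2-one
Conditions: Dess–Martin periodinane, CH2Cl2, 0 °C to rt
Reagents that add atoms: none
Why: Dess–Martin oxidation of the secondary alcohol should give the ketone under near-neutral conditions, removing the uncontrolled carbinol centre and leaving the non-epimerisable (R) centre and the exocyclic alkene in place.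

**Compound list**

1 | geranyl acetate, (2E)-3,7-dimethylocta-2,6-dien-1-yl acetate | CC(C)=CCC/C(C)=C/COC(C)=O | starting material
2 | (2E)-5-[(2R)-3,3-dimethyloxiran-2-yl]-3-methylpent-2-en-1-yl acetate | CC1(C)O[C@@H]1CC/C(C)=C/COC(C)=O | intermediate
3 | (2E)-5-[(2R)-3,3-dimethyloxiran-2-yl]-3-methylpent-2-en-1-ol | CC1(C)O[C@@H]1CC/C(C)=C/CO | intermediate
4 | 2,3-dibromoprop-1-ene | C=C(Br)CBr | starting material
5 | (1,3-dioxolan-2-ylmethyl)magnesium bromide | Br[Mg]CC1OCCO1 | starting material
6 | 2-(3-bromobut-3-en-1-yl)-1,3-dioxolane | C=C(Br)CCC1OCCO1 | intermediate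
7 | [4-(1,3-dioxolan-2-yl)but-1-en-2-yl]magnesium bromide | C=C([Mg]Br)CCC1OCCO1 | intermediate
8 | (2E,6R)-6-[4-(1,3-dioxolan-2-yl)but-1-en-2-yl]-3,7-dimethyloct-2-ene-1,7-diol | CC(C)(O)[C@@H](C(=C)CCC1OCCO1)CC/C(C)=C/CO | intermediate
9 | 1-(2-hydroxy-6-methylphenyl)ethan-1-one | CC(=O)c1c(C)cccc1O | starting material
10 | 4-hydroxy-5-methyl-2H-chromen-2-one | Cc1cccc2oc(=O)cc(O)c12 | intermediate
11 | 4-{[(2E,6R)-6-[4-(1,3-dioxolan-2-yl)but-1-en-2-yl]-7-hydroxy-3,7-dimethyloct-2-en-1-yl]oxy}-5-methyl-2H-chromen-2-one | CC(C)(O)[C@@H](C(=C)CCC1OCCO1)CC/C(C)=C/COc1cc(=O)oc2cccc(C)c12 | intermediate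
12 | (5R,8E)-5-(2-hydroxypropan-2-yl)-8-methyl-10-[(5-methyl-2-oxo-2H-chromen-4-yl)oxy]-4-methylidenedec-8-enal | CC(C)(O)[C@@H](C(=C)CCC=O)CC/C(C)=C/COc1cc(=O)oc2cccc(C)c12 | intermediate
13 | 4-{[(2E)-5-[(1R)-2,2-dimethyl-6-methylidene-3-(triethylsilyloxy)cyclohexyl]-3-methylpent-2-en-1-yl]oxy}-5-methyl-2H-chromen-2-one (both epimers at the silyloxy carbon) | C=C1CCC(O[Si](CC)(CC)CC)C(C)(C)[C@@H]1CC/C(C)=C/COc1cc(=O)oc2cccc(C)c12 | intermediate
14 | 4-{[(2E)-5-[(1R)-3-hydroxy-2,2-dimethyl-6-methylidenecyclohexyl]-3-methylpent-2-en-1-yl]oxy}-5-methyl-2H-chromen-2-one (both epimers at the carbinol carbon) | C=C1CCC(O)C(C)(C)[C@@H]1CC/C(C)=C/COc1cc(=O)oc2cccc(C)c12 | intermediate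
15 | 4-{[(2E)-5-[(1R)-2,2-dimethyl-6-methylidene-3-oxocyclohexyl]-3-methylpent-2-en-1-yl]oxy}-5-methyl-2H-chromen-2-one | C=C1CCC(=O)C(C)(C)[C@@H]1CC/C(C)=C/COc1cc(=O)oc2cccc(C)c12 | target

**Step count and risks**

Total step count: 9 (steps 3 and 5 prepare the two side fragments). Longest linear sequence: 7 steps (1, 2, 4, 6, 7, 8, 9).

Steps most likely to fail:

1. Step 8 (proposed new method). The tertiary radical may be reduced or quenched by hydrogen-atom abstraction before it cyclises, the titanium Lewis acid may trigger carbonyl-ene closure of the aldehyde onto the methylidene group, or the aldehyde may couple reductively under Zn/Et3SiCl. The fallback uses known chemistry and closes the ring at a different bond. It sets out from 10: O-alkylation with commercial (2E,6E)-farnesyl bromide (K2CO3, acetone) would give 5-methyl-4-{[(2E,6E)-3,7,11-trimethyldodeca-2,6,10-trien-1-yl]oxy}-2H-chromen-2-one F1. Epoxidation of its terminal alkene with Oxone and the enantiomeric Shi ketone (from L-sorbose), stopped at partial conversion, would give 4-{[(2E,6E)-9-[(2S)-3,3-dimethyloxiran-2-yl]-3,7-dimethylnona-2,6-dien-1-yl]oxy}-5-methyl-2H-chromen-2-one F2. Cp2TiCl (from Cp2TiCl2 and Mn, THF) would then open the epoxide to the tertiary radical, which closes 6-endo through a chair onto the central alkene; the resulting tertiary organotitanium loses a methyl hydrogen to leave the exocyclic alkene. This established epoxypolyene radical cyclisation is expected to deliver the cis-(1R,3S) diastereomer of 14, where the route is rejoined for step 9.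

2. Step 4. Substitution at the hindered oxirane carbon beside the quaternary centre may be slow, so that magnesium-halide-induced rearrangement of the epoxide to a ketone or opening by bromide competes. The fallback sets out from 3: LiC≡CH·H2NCH2CH2NH2 in DMSO should open the epoxide at the same carbon with inversion to give (2E,6R)-6-ethynyl-3,7-dimethyloct-2-ene-1,7-diol F3. CpRu(cod)Cl-catalysed Alder-ene-type coupling of the terminal alkyne with allyl alcohol (NH4PF6, aqueous DMF, 100 °C) joins the internal alkyne carbon to the alkene terminus and tautomerises the enol, and should give (5R,8E)-10-hydroxy-5-(2-hydroxypropan-2-yl)-8-methyl-4-methylidenedec-8-enal F4. Mitsunobu etherification of F4 with 10 then gives 12, where the route is rejoined before step 8.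

3. Step 6. The ambident coumarin may be alkylated at C3 or at the lactone carbonyl oxygen instead of O4, or the allylic system may react with SN2' transposition. The fallback sets out from 10: POCl3 at 110 °C should give 4-chloro-5-methyl-2H-chromen-2-one F5. The sodium alkoxide formed from 8 with one equivalent of NaH at the primary hydroxyl (THF, 0 °C) should then displace chloride by addition–elimination at C4, which fixes the site of etherification and gives 11, where the route is rejoined before step 7.

**Further compounds**

F1 | step 8 | 5-methyl-4-{[(2E,6E)-3,7,11-trimethyldodeca-2,6,10-trien-1-yl]oxy}-2H-chromen-2-one | CC(C)=CCC/C(C)=C/CC/C(C)=C/COc1cc(=O)oc2cccc(C)c12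
F2 | step 8 | 4-{[(2E,6E)-9-[(2S)-3,3-dimethyloxiran-2-yl]-3,7-dimethylnona-2,6-dien-1-yl]oxy}-5-methyl-2H-chromen-2-one | CC1(C)O[C@H]1CC/C(C)=C/CC/C(C)=C/COc1cc(=O)oc2cccc(C)c12
F3 | step 4 | (2E,6R)-6-ethynyl-3,7-dimethyloct-2-ene-1,7-diol | CC(C)(O)[C@@H](C#C)CC/C(C)=C/CO
F4 | step 4 | (5R,8E)-10-hydroxy-5-(2-hydroxypropan-2-yl)-8-methyl-4-methylidenedec-8-enal | CC(C)(O)[C@@H](C(=C)CCC=O)CC/C(C)=C/CO
F5 | step 6 | 4-chloro-5-methyl-2H-chromen-2-one | Cc1cccc2oc(=O)cc(Cl)c12
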